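(All runs were computed for an exercise, and the scatter is random.)

In a one-step world, starting material would become target and stay there, but these flasks also lose target.

| flask | starting material | other conformer | remark | time |
|---|---|---|---|---|
| green | 0.15 M (fed, over 2.5 h) | 0.015 M | the very flask that is asked about, followed so far |  |
| teal | 0.15 M (fed, over 2.5 h) | 0.022 M | run made earlier |  |
| flask | 0.15 M (fed, over 2.5 h) | 0.0150 M |  | 25 h |

| run | time / h | target / % | starting material / % |
|---|---|---|---|
| green | 0.333 | 1.1 | 11.7 |
| green | 0.667 | 5.0 | 18.8 |
| green | 1.00 | 8.0 | 22.4 |
| green | 1.50 | 15.3 | 27.8 |
| green | 2.50 | 26.3 | 30.9 |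
| green | 5.00 | 17.4 | 2.4 |
| teal | 4.00 | 21.4 | 6.5 |
| teal | 8.00 | 4.6 | 0.6 |
| teal | 12.0 | 0.8 | 0.3 |
| teal | 15.0 | 0 | 0.3 |
| teal | 20.0 | 0.5 | 0 |
| teal | 25.0 | 0.9 | 0 |

(readings scatter by 0.5 percentage points)

- percent here means starting material units held: one side product counts as two
- what was read earlier has a scatter of 0.5 percentage points, one standard deviation
- steps thought possible: starting material <-> other conformer; starting material -> target; other conformer -> isomer of the product; other conformer <-> third conformer; third conformer -> third product; starting material + target -> side product; target -> over-reaction product A; target -> over-reaction product B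
- percentages count the whole charge, also what has not yet gone in

- time up to 25 h at which target stands highest
- the amount of target, in percent of the starting material and other conformer together charged, at that time

1. In the teal flask, after the feed, target falls from 21.4% to 4.6% in 4.00 h. That gives a pseudo-first-order loss constant of 0.384 h⁻¹. Its half-life of 1.81 h is far shorter than 25 h, so target in the teal flask runs down towards zero.

2. In the green flask, the rise from 1.50 h to 2.50 h plus this loss gives a formation constant of 0.647 h⁻¹. After the feed, green starting material falls at 1.02 h⁻¹.

3. Green target therefore leaves the feed with a net gain of 0.0989 h⁻¹, as a fraction of the charge. Freezing the gain's rate of decline, it reaches zero after 0.408 h. The rise is a triangle of 2 percentage points, so this reckoning puts the green peak at 2.91 h and 28.3%.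

4. Teal looks nearly the same, with the same feed but more other conformer. Percentages count both charges, so the quantity to carry is the starting-material share, starting material divided by both charges: 90.9% in green, lower in teal at 87.2%. As an estimate for flasks with this feed and this charge of starting material, the rule is to hold the peak divided by this share fixed.

The forecast gives 3 h and 27.7%, slightly below this reckoning's amount, and says of the end of dosing: “so it is still climbing”.

    starting material ⇌ other conformer (K = 0.160, k = 0.610 h⁻¹)
    starting material → target (k = 0.730 h⁻¹)
    other conformer → isomer of the product (k = 0.970 h⁻¹)
    other conformer ⇌ third conformer (K = 5.50, k = 11.0 h⁻¹)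
    third conformer → third product (k = 1.30 h⁻¹)
    starting material + target → side product (k = 1.20 L mol⁻¹ h⁻¹)
    target → over-reaction product A (k = 4.00 × 10⁻⁴ h⁻¹)
    target → over-reaction product B (k = 0.470 h⁻¹)

The flask peaks at 2.94 h with 26.9%, which is 29.6% on the share. During the feed, starting material built up to 30.2% at 2.50 h while target passed on to over-reaction product B, which stood at 13.9%. After the feed, starting material fell to 18.7% by 2.94 h, and over-reaction product B reached 58.2% by 12.5 h. The neighbour with 0.0060 M of other conformer has a share of 96.2%, so the rule gives 28.5%, and that flask peaks at 27.9%.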